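**Plan**

- Numbering (carotenoid): hydroxylated ring C1–C6 (C1 gem-dimethyl, C3 carbinol, C5 methyl), triple bond C7≡C8, ε-ring primed.
- Retrosynthesis: a Wittig cut at C11=C12 gives C25 phosphonium salt 18 and C15 hydroxy-enynal 11. Salt 18 is cut at C11'=C12' into the (R)-α-ionone-derived C15 salt 14 and C10 dialdehyde 15. Enynal 11 is cut at C6–C7 (Sonogashira) into enol triflate 7 and enynol 8. The six-membered ketone behind 7 is cut at C4–C5/C5–C6: C5 with its methyl is excised, leaving cyclopentanone 5.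
- Enabling feature: C6 lies between the quaternary C1 and the methyl-bearing C5. In 5 the carbonyl carbon (future C6) therefore has one fully substituted neighbour and one CH2 neighbour (future C4). A CHMe unit from diazoethane can enter only the C6–C4 bond, the product cannot homologate twice, and its single α-hydrogen fixes the C5=C6 enol triflate.
- Forward order: five-membered ring (1 → 5), enlargement to the six-membered ring (6), triflate, C6–C7 coupling, oxidation to 11; ε-half 12 → 14 → 16 → 18; the final C11=C12 Wittig joins the halves.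
- Stereochemistry: C3 from Cu-catalysed enantioselective conjugate borylation of achiral enone 2 (oxidised with retention); C6' from (R)-α-ionone; 9E from 8; the other E double bonds from 15 and from thermal equilibration after each Wittig step.

Key step: step 4

Remark: (R)-α-ionone 12 (the natural dextrorotatory enantiomer) and the all-E C10 dialdehyde 15 are taken as purchasable; diazoethane is used as a separately prepared ether solution.

**Route**

Step 1
Reactants: 1 2,2-dimethylcyclopentan-1-one
Product: 2 5,5-dimethylcyclopent-2-en-1-one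
Conditions: IBX (2 equiv), DMSO, 80 °C
Reagents that add atoms: none
Why: IBX dehydrogenation of a ketone to its enone via the enol; only one α-carbon of 1 carries hydrogens, so a single enone can form.

Step 2
Reactants: 2 5,5-dimethylcyclopent-2-en-1-one
Product: 4 (4S)-4-hydroxy-2,2-dimethylcyclopentan-1-one, via pinacol boronate 3 (not isolated)
Conditions: CuCl (3 mol %), NaOtBu (4 mol %), Josiphos/Taniaphos-type ferrocenyl bisphosphine (3 mol %, antipode chosen for 4S), B2pin2 (1.1 equiv), MeOH (2 equiv), THF, rt; then NaBO3·4H2O, THF/H2O, rt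
Reagents that add atoms: bis(pinacolato)diboron, CC1(C)OB(OC1(C)C)B1OC(C)(C)C(C)(C)O1 (boron of 3); sodium perborate, O=BO[O-].[Na+] (oxygen of 4)
Why: Cu-catalysed asymmetric conjugate borylation of a cyclic enone, in which the chiral bisphosphine–Cu–Bpin species adds to one face of the flat enone and sets the future C3, followed by C–B oxidation with retention.

Step 3
Reactants: 4 (4S)-4-hydroxy-2,2-dimethylcyclopentan-1-one
Product: 5 (4S)-4-[(tert-butyldimethylsilyl)oxy]-2,2-dimethylcyclopentan-1-one
Conditions: TBSCl, imidazole, DMF, rt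
Reagents that add atoms: tert-butyldimethylsilyl chloride, CC(C)(C)[Si](C)(C)Cl
Why: Standard silylation of a secondary alcohol, which shields the hydroxyl from the diazoalkane/Lewis acid of step 4 and the base of step 5.

Step 4
Reactants: 5 (4S)-4-[(tert-butyldimethylsilyl)oxy]-2,2-dimethylcyclopentan-1-one
Product: 6 (4R)-4-[(tert-butyldimethylsilyl)oxy]-2,2,6-trimethylcyclohexan-1-one (both C6 epimers)
Conditions: Me3Al (1.2 equiv), CH2Cl2, −78 °C; CH3CHN2 (Et2O solution, 1.5 equiv), −78 → −20 °C
Reagents that add atoms: diazoethane, CC=[N+]=[N-]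
Why: Me3Al activates the carbonyl of 5 (future C6), the diazo carbon of diazoethane adds to it, and the β-oxido diazonium intermediate loses N2 while the ring CH2 (future C4) shifts from C6 to the CHMe carbon (future C5). The closest known reaction type is the Lewis acid-promoted Büchner–Curtius–Schlotterbeck (Tiffeneau–Demjanov-type) homologation of cyclic ketones with diazoalkanes. No ring is closed; the cyclopentanone is enlarged to the cyclohexanone by a 1,2-alkyl shift that formally inserts CHMe into the C6–C4 bond. The new CHMe stereocenter is not controlled and need not be, because step 5 makes it sp2, while the silyloxy carbon takes no part in any bond change and keeps its configuration (its descriptor changes from S to R only because the CIP order of its two ring branches changes). The step needs migration of the CH2 and not of the quaternary carbon, which the gem-dimethyl group should secure by keeping the incoming diazoalkane and the departing N2 on the unhindered side, the preference known from the D-homologation of 17-keto steroids. It also needs a single insertion, which should follow because 6 is α,α,α'-trisubstituted and far more hindered than 5, and the low temperature with the oxophilic aluminium promoter should disfavour epoxide formation and β-elimination of the silyloxy group.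

Step 5
Reactants: 6 (4R)-4-[(tert-butyldimethylsilyl)oxy]-2,2,6-trimethylcyclohexan-1-one
Product: 7 (4R)-4-[(tert-butyldimethylsilyl)oxy]-2,6,6-trimethylcyclohex-1-en-1-yl trifluoromethanesulfonate
Conditions: LDA, THF, −78 → 0 °C; PhNTf2, 0 °C → rt
Reagents that add atoms: N-phenylbis(trifluoromethanesulfonimide), O=S(=O)(N(c1ccccc1)S(=O)(=O)C(F)(F)F)C(F)(F)F
Why: Enolate O-triflation; 6 has a single α-hydrogen, so both epimers converge on one tetrasubstituted enol triflate (the C5=C6 bond), and the silyloxy group is γ to the carbonyl and cannot be eliminated.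

Step 6
Reactants: 7 (4R)-4-[(tert-butyldimethylsilyl)oxy]-2,6,6-trimethylcyclohex-1-en-1-yl trifluoromethanesulfonate; 8 (2E)-3-methylpent-2-en-4-yn-1-ol
Product: 9 (2E)-5-[(4R)-4-[(tert-butyldimethylsilyl)oxy]-2,6,6-trimethylcyclohex-1-en-1-yl]-3-methylpent-2-en-4-yn-1-ol
Conditions: Pd(PPh3)4 (5 mol %), CuI (10 mol %), Et3N, DMF, 50 °C, degassed
Reagents that add atoms: none
Why: Sonogashira coupling of a vinyl triflate with a terminal alkyne forms C6–C7; the 2,6,6-trimethylcyclohexenyl triflate motif is an established partner in Pd couplings, and the free primary alcohol and the E double bond of 8 are not touched.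

Step 7
Reactants: 9 (2E)-5-[(4R)-4-[(tert-butyldimethylsilyl)oxy]-2,6,6-trimethylcyclohex-1-en-1-yl]-3-methylpent-2-en-4-yn-1-ol
Product: 10 (1R)-4-[(3E)-5-hydroxy-3-methylpent-3-en-1-yn-1-yl]-3,5,5-trimethylcyclohex-3-en-1-ol
Conditions: TBAF, THF, 0 °C → rt
Reagents that add atoms: none
Why: Fluoride-mediated cleavage of the silyl ether, done here so that no deprotection is needed on the finished polyene.

Step 8
Reactants: 10 (1R)-4-[(3E)-5-hydroxy-3-methylpent-3-en-1-yn-1-yl]-3,5,5-trimethylcyclohex-3-en-1-ol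
Product: 11 (2E)-5-[(4R)-4-hydroxy-2,6,6-trimethylcyclohex-1-en-1-yl]-3-methylpent-2-en-4-ynal
Conditions: activated MnO2 (excess), CH2Cl2, rt, dark
Reagents that add atoms: none
Why: MnO2 oxidises allylic alcohols selectively, so the primary allylic alcohol should give the enynal while the homoallylic ring alcohol stays.

Step 9
Reactants: 12 (R)-α-ionone
Product: 13 (1E)-3-methyl-1-[(1R)-2,6,6-trimethylcyclohex-2-en-1-yl]penta-1,4-dien-3-ol (both C3 epimers)
Conditions: CH2=CHMgBr, THF, −20 → 0 °C; aq. NH4Cl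
Reagents that add atoms: vinylmagnesium bromide, C=C[Mg]Br
Why: 1,2-Grignard addition to the methyl ketone of the enone; the new carbinol centre is lost in step 10 and the ring stereocenter is not involved.

Step 10
Reactants: 13 (1E)-3-methyl-1-[(1R)-2,6,6-trimethylcyclohex-2-en-1-yl]penta-1,4-dien-3-ol
Product: 14 [(2E,4E)-3-methyl-5-[(1R)-2,6,6-trimethylcyclohex-2-en-1-yl]penta-2,4-dien-1-yl]triphenylphosphonium bromide
Conditions: PPh3·HBr, MeOH, rt; crystallisation
Reagents that add atoms: triphenylphosphine hydrobromide, [Br-].[PH+](c1ccccc1)(c1ccccc1)c1ccccc1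
Why: Acid-induced ionisation of the tertiary bis-allylic alcohol to a pentadienyl cation and capture by PPh3 at the primary terminus (allylic transposition) gives the conjugated E,E salt, the standard vinyl-ionol to C15 Wittig salt conversion.

Step 11
Reactants: 14 [(2E,4E)-3-methyl-5-[(1R)-2,6,6-trimethylcyclohex-2-en-1-yl]penta-2,4-dien-1-yl]triphenylphosphonium bromide; 15 (2E,4E,6E)-2,7-dimethylocta-2,4,6-trienedial
Product: 16 (2E,4E,6E,8E,10E,12E)-2,7,11-trimethyl-13-[(1R)-2,6,6-trimethylcyclohex-2-en-1-yl]trideca-2,4,6,8,10,12-hexaenal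
Conditions: NaOMe, CH2Cl2/MeOH, 0 °C → rt, 15 in excess (3 equiv), slow addition of 14; then heptane, 80 °C
Reagents that add atoms: none
Why: Wittig olefination forms C11'=C12'; the excess of the symmetric dialdehyde should favour mono-olefination, and the hindered Z isomer at the new bond should equilibrate thermally to E.

Step 12
Reactants: 16 (2E,4E,6E,8E,10E,12E)-2,7,11-trimethyl-13-[(1R)-2,6,6-trimethylcyclohex-2-en-1-yl]trideca-2,4,6,8,10,12-hexaenal
Product: 17 (2E,4E,6E,8E,10E,12E)-2,7,11-trimethyl-13-[(1R)-2,6,6-trimethylcyclohex-2-en-1-yl]trideca-2,4,6,8,10,12-hexaen-1-ol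
Conditions: NaBH4, EtOH/THF, 0 °C
Reagents that add atoms: none
Why: Borohydride 1,2-reduction of a polyenal to the allylic alcohol, leaving the polyene intact.

Step 13
Reactants: 17 (2E,4E,6E,8E,10E,12E)-2,7,11-trimethyl-13-[(1R)-2,6,6-trimethylcyclohex-2-en-1-yl]trideca-2,4,6,8,10,12-hexaen-1-ol
Product: 18 [(2E,4E,6E,8E,10E,12E)-2,7,11-trimethyl-13-[(1R)-2,6,6-trimethylcyclohex-2-en-1-yl]trideca-2,4,6,8,10,12-hexaen-1-yl]triphenylphosphonium bromide
Conditions: PPh3·HBr, MeOH/CH2Cl2, 0 °C → rt, dark
Reagents that add atoms: triphenylphosphine hydrobromide, [Br-].[PH+](c1ccccc1)(c1ccccc1)c1ccccc1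
Why: Conversion of a polyenyl allylic alcohol into its phosphonium salt through the delocalised cation, the same reaction type as the retinol to retinyl phosphonium salt conversion.

Step 14
Reactants: 18 [(2E,4E,6E,8E,10E,12E)-2,7,11-trimethyl-13-[(1R)-2,6,6-trimethylcyclohex-2-en-1-yl]trideca-2,4,6,8,10,12-hexaen-1-yl]triphenylphosphonium bromide; 11 (2E)-5-[(4R)-4-hydroxy-2,6,6-trimethylcyclohex-1-en-1-yl]-3-methylpent-2-en-4-ynal
Product: 19 (3R,6'R)-7,8-didehydro-β,ε-caroten-3-ol (all-E; target)
Conditions: NaOMe, CH2Cl2/MeOH, rt, Ar, dark; then EtOH, 60 °C; crystallisation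
Reagents that add atoms: none
Why: Wittig olefination forms C11=C12; the ylide is placed on the non-acetylenic half so that the 9E bond next to the triple bond is never part of an allylic ylide, the hindered 11Z isomer should equilibrate to E on gentle heating, and the free hydroxyl is tolerated.

**Compound list**

1 | 2,2-dimethylcyclopentan-1-one | O=C1CCCC1(C)C | starting material
2 | 5,5-dimethylcyclopent-2-en-1-one | O=C1C=CCC1(C)C | intermediate
3 | (4S)-2,2-dimethyl-4-(4,4,5,5-tetramethyl-1,3,2-dioxaborolan-2-yl)cyclopentan-1-one | O=C1C[C@@H](B2OC(C)(C)C(C)(C)O2)CC1(C)C | intermediate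
4 | (4S)-4-hydroxy-2,2-dimethylcyclopentan-1-one | O=C1C[C@@H](O)CC1(C)C | intermediate
5 | (4S)-4-[(tert-butyldimethylsilyl)oxy]-2,2-dimethylcyclopentan-1-one | O=C1C[C@@H](O[Si](C)(C)C(C)(C)C)CC1(C)C | intermediate
6 | (4R)-4-[(tert-butyldimethylsilyl)oxy]-2,2,6-trimethylcyclohexan-1-one (both C6 epimers) | CC1C[C@@H](O[Si](C)(C)C(C)(C)C)CC(C)(C)C1=O | intermediate
7 | (4R)-4-[(tert-butyldimethylsilyl)oxy]-2,6,6-trimethylcyclohex-1-en-1-yl trifluoromethanesulfonate | FC(F)(F)S(=O)(=O)OC1=C(C)C[C@@H](O[Si](C)(C)C(C)(C)C)CC1(C)C | intermediate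
8 | (2E)-3-methylpent-2-en-4-yn-1-ol | C#C/C(C)=C/CO | starting material
9 | (2E)-5-[(4R)-4-[(tert-butyldimethylsilyl)oxy]-2,6,6-trimethylcyclohex-1-en-1-yl]-3-methylpent-2-en-4-yn-1-ol | OC/C=C(\C)C#CC1=C(C)C[C@@H](O[Si](C)(C)C(C)(C)C)CC1(C)C | intermediate
10 | (1R)-4-[(3E)-5-hydroxy-3-methylpent-3-en-1-yn-1-yl]-3,5,5-trimethylcyclohex-3-en-1-ol | OC/C=C(\C)C#CC1=C(C)C[C@@H](O)CC1(C)C | intermediate
11 | (2E)-5-[(4R)-4-hydroxy-2,6,6-trimethylcyclohex-1-en-1-yl]-3-methylpent-2-en-4-ynal | O=C/C=C(\C)C#CC1=C(C)C[C@@H](O)CC1(C)C | intermediate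
12 | (R)-α-ionone, (3E)-4-[(1R)-2,6,6-trimethylcyclohex-2-en-1-yl]but-3-en-2-one | CC(=O)/C=C/[C@H]1C(C)=CCCC1(C)C | starting material
13 | (1E)-3-methyl-1-[(1R)-2,6,6-trimethylcyclohex-2-en-1-yl]penta-1,4-dien-3-ol (both C3 epimers) | C=CC(C)(O)/C=C/[C@H]1C(C)=CCCC1(C)C | intermediate
14 | [(2E,4E)-3-methyl-5-[(1R)-2,6,6-trimethylcyclohex-2-en-1-yl]penta-2,4-dien-1-yl]triphenylphosphonium bromide | [Br-].c1ccccc1[P+](c1ccccc1)(c1ccccc1)C/C=C(C)/C=C/[C@H]1C(C)=CCCC1(C)C | intermediate
15 | (2E,4E,6E)-2,7-dimethylocta-2,4,6-trienedial | O=C/C(C)=C/C=C/C=C(C)/C=O | starting material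
16 | (2E,4E,6E,8E,10E,12E)-2,7,11-trimethyl-13-[(1R)-2,6,6-trimethylcyclohex-2-en-1-yl]trideca-2,4,6,8,10,12-hexaenal | O=C/C(C)=C/C=C/C=C(C)/C=C/C=C(C)/C=C/[C@H]1C(C)=CCCC1(C)C | intermediate
17 | (2E,4E,6E,8E,10E,12E)-2,7,11-trimethyl-13-[(1R)-2,6,6-trimethylcyclohex-2-en-1-yl]trideca-2,4,6,8,10,12-hexaen-1-ol | OC/C(C)=C/C=C/C=C(C)/C=C/C=C(C)/C=C/[C@H]1C(C)=CCCC1(C)C | intermediate
18 | [(2E,4E,6E,8E,10E,12E)-2,7,11-trimethyl-13-[(1R)-2,6,6-trimethylcyclohex-2-en-1-yl]trideca-2,4,6,8,10,12-hexaen-1-yl]triphenylphosphonium bromide | [Br-].c1ccccc1[P+](c1ccccc1)(c1ccccc1)C/C(C)=C/C=C/C=C(C)/C=C/C=C(C)/C=C/[C@H]1C(C)=CCCC1(C)C | intermediate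
19 | (3R,6'R)-7,8-didehydro-β,ε-caroten-3-ol (all-E) | CC1=CCCC(C)(C)[C@H]1/C=C/C(C)=C/C=C/C(C)=C/C=C/C=C(C)/C=C/C=C(\C)C#CC1=C(C)C[C@@H](O)CC1(C)C | target

**Summary**

Total step count: 14. Longest linear sequence: 9 steps (steps 1–8, then 14) from 1; the ε-half takes 6 steps (9–14) from 12.

Steps most likely to fail:

1. Step 4. What may go wrong: migration of the quaternary carbon instead of the CH2 (the silyloxy group lowers the migratory aptitude of the CH2 arm), competing epoxide formation, or Lewis acid-induced β-elimination of the silyloxy group. Fallback, setting out from 5 and returning at 7: soft enolisation (TMSOTf, Et3N, CH2Cl2, 0 °C) can only give the trimethylsilyl enol ether F1 on the CH2 side. Chloro(methyl)carbene (CH3CHCl2, n-BuLi, Et2O, −35 °C) adds to this double bond to give the siloxy-chlorocyclopropane F2. Its thermal disrotatory opening with loss of chlorotrimethylsilane (toluene, Et3N, reflux) must break the ring-fusion bond and should give the 2-methylcyclohexenone F3. Conjugate reduction with L-Selectride (THF, −78 °C) and trapping of the enolate with PhNTf2 should then give 7, so the regiochemistry of the carbon insertion is enforced by the position of the enol ether.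

2. Step 14. What may go wrong: poor E/Z control at the new C11=C12 bond, base-induced stereomutation of the 9,10-double bond of the enynal, and decay of the long polyenyl ylide. Fallback, setting out from 17 and returning at 19: PBr3 (cat. pyridine, Et2O, −20 °C) gives the allylic bromide F4. Michaelis–Becker reaction with NaP(O)(OEt)2 (THF, 0 °C) gives the phosphonate F5. Horner–Wadsworth–Emmons olefination of 11 with F5 (KOtBu, 2.2 equiv, THF, −30 °C → rt) should give 19 with higher E preference and a water-soluble phosphate by-product.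

3. Step 6. What may go wrong: slow oxidative addition into the hindered tetrasubstituted triflate, with oxidative homocoupling of the enynol and hydrolysis of the triflate taking over. Fallback, setting out from 6 (and 8) and returning at 10: 8 is silylated (TBSCl, imidazole) to the silyl ether F6. Its lithium acetylide (n-BuLi, THF, −78 °C) adds to ketone 6 to give the tertiary propargylic carbinol F7. Dehydration (POCl3, pyridine, 60 °C) can only remove the single ring hydrogen next to the carbinol carbon and should give the bis-silyl ether F8. TBAF then removes both silyl groups and gives 10.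

**Further compounds**

F1 | step 4 | tert-butyl{[(1S)-4,4-dimethyl-3-[(trimethylsilyl)oxy]cyclopent-2-en-1-yl]oxy}dimethylsilane | C[Si](C)(C)OC1=C[C@@H](O[Si](C)(C)C(C)(C)C)CC1(C)C
F2 | step 4 | tert-butyl{[(2S)-6-chloro-4,4,6-trimethyl-5-[(trimethylsilyl)oxy]bicyclo[3.1.0]hexan-2-yl]oxy}dimethylsilane (cyclopropane diastereomers) | CC1(Cl)C2[C@@H](O[Si](C)(C)C(C)(C)C)CC(C)(C)C12O[Si](C)(C)C
F3 | step 4 | (4S)-4-[(tert-butyldimethylsilyl)oxy]-2,6,6-trimethylcyclohex-2-en-1-one | CC1=C[C@@H](O[Si](C)(C)C(C)(C)C)CC(C)(C)C1=O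
F4 | step 14 | (1R)-1-[(1E,3E,5E,7E,9E,11E)-13-bromo-3,7,12-trimethyltrideca-1,3,5,7,9,11-hexaen-1-yl]-2,6,6-trimethylcyclohex-2-ene | BrC/C(C)=C/C=C/C=C(C)/C=C/C=C(C)/C=C/[C@H]1C(C)=CCCC1(C)C
F5 | step 14 | diethyl [(2E,4E,6E,8E,10E,12E)-2,7,11-trimethyl-13-[(1R)-2,6,6-trimethylcyclohex-2-en-1-yl]trideca-2,4,6,8,10,12-hexaen-1-yl]phosphonate | CCOP(=O)(OCC)C/C(C)=C/C=C/C=C(C)/C=C/C=C(C)/C=C/[C@H]1C(C)=CCCC1(C)C
F6 | step 6 | tert-butyldimethyl{[(2E)-3-methylpent-2-en-4-yn-1-yl]oxy}silane | C#C/C(C)=C/CO[Si](C)(C)C(C)(C)C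
F7 | step 6 | (4R)-4-[(tert-butyldimethylsilyl)oxy]-1-[(3E)-5-[(tert-butyldimethylsilyl)oxy]-3-methylpent-3-en-1-yn-1-yl]-2,2,6-trimethylcyclohexan-1-ol (diastereomers at C1 and C6) | CC1C[C@@H](O[Si](C)(C)C(C)(C)C)CC(C)(C)C1(O)C#C/C(C)=C/CO[Si](C)(C)C(C)(C)C
F8 | step 6 | tert-butyl{[(2E)-5-[(4R)-4-[(tert-butyldimethylsilyl)oxy]-2,6,6-trimethylcyclohex-1-en-1-yl]-3-methylpent-2-en-4-yn-1-yl]oxy}dimethylsilane | CC(C)(C)[Si](C)(C)OC/C=C(\C)C#CC1=C(C)C[C@@H](O[Si](C)(C)C(C)(C)C)CC1(C)C
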